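(The rate constants are invented; the rest is arithmetic.)

Counted by substrate the flask keeps its total, and a substrate can take up partner twice, once to first product and once more to bis adduct.

all flasks: substrate 0.34 M; time 15 d

|  | partner | remark |
|---|---|---|
| zeta | 0.880 M (in portions, 2) | the portions of partner follow each other after 15 h, the first at the start |
| eta | 0.440 M (in portions, 2) | the portions of partner follow each other after 15 h, the first at the start |

    substrate + partner → first product (k1 = 0.025 M⁻¹ min⁻¹)
    partner + first product → bis adduct (k2 = 0.029 M⁻¹ min⁻¹)
    substrate + first product → side product (k3 = 2.6 × 10⁻⁴ M⁻¹ min⁻¹)
    partner → decomposed reagent (k4 = 2.5 × 10⁻⁴ min⁻¹)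
    first product → over-reaction product (k5 = 9.0 × 10⁻⁵ min⁻¹)

- a species is counted by the substrate in it: one side product counts as two
- run time (zeta): 15 d

* which of the two there is more of at the end, zeta (bis adduct / first product)
* which of the two there is more of at the end, eta (bis adduct / first product)
* final first product, as a percentage of the substrate charged, in zeta
* final first product, as a percentage of the substrate charged, in eta

First I ask whether the partner can fill those places. The cover C, the partner charged over twice the substrate charged, is 0.647 in eta and 1.29 in zeta, so on paper partner is the limiting reagent in eta and in surplus in zeta.

Next I ask which comes first, filling or decay. With eta's whole charge there at once, first product has a half-life of 0.91 h by step 2, far shorter than the 5.3 d by step 5 and shorter than the 1.9 d of partner by step 4. So I solve the fast end first and join the slow end to it.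

With C above one in zeta I take no place to stay open, so I reckon first product at 0 % and more bis adduct.

In eta the uncovered share is 0.353, and the open places per substrate are twice that. Substrate left over holds two of them and first product one. Since k2/k1 is 1.16, I roughly take the two as equal in amount, which gives first product a third of the open places, or 23.5 %. Step 5 over 15 d then leaves a share 0.143, so I expect 3.37 %, and more bis adduct.

The forecast says bis adduct in zeta with <0.001 % first product, and bis adduct in eta with 3 %: “first product then decays”. Its eta start is 0.30 of the substrate, which is not the figure I took, and it counts a loss to leftover substrate as well, which I did not.

The flask gives bis adduct in zeta, 95.6 % against 0 % first product, and bis adduct in eta, 46.7 % against 3.09 %.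

With C at 0.647, eta ends with 0 % of its partner free, and with step 5 stopped its first product ends at 20.9 % instead of 3.09 %. A neighbouring flask, like zeta but with 0.58 M of substrate, has C of 0.759, which puts it on eta's side, and the same reckoning gives 2.30 %. That flask ends with 2.31 % first product.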